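The readings are calculated on assumed constants; scatter was added.

- The 3 questions are taken here through one ratio, the leak ratio ρ, which is D formed per G formed, and the excess of G over D equals (one minus ρ) over (one plus ρ).

| setting | south | larch | maple |
|---|---|---|---|
| L | 0.53 M | 0.53 M | 0.53 M |
| Z | 0.53 M | 0.53 M | 0.53 M |
| Q | 0.53 M | 0.530 M | 0.530 M |
| E | 7.9 mM | 5.3 mM | 5.3 mM |
| remark | run made earlier |  |  |
| time |  | 8.0 min | 2.0 min |

south run (percent of the L and Z together charged)

| time / s | G / % | D / % | L / % |
|---|---|---|---|
| 10.0 | 2.4 | 0 | 47.5 |
| 20.0 | 5.9 | 0 | 44.5 |
| 30.0 | 8.2 | 0 | 43.2 |
| 50.0 | 10.7 | 0 | 39.7 |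

(scatter of a reading: 1 percentage point)

- E is single-handed; L and Z are mirror images of each other, charged as a racemate, each of them at the stated concentration
- an excess is the difference of the two amounts in percent of their sum
- an excess is below zero if the other one leads
- no earlier run changes the charge of E; that part of a forecast is a guess

1. which of the two ends with the higher excess of G over D in the product ("neither" if they lie within 2 percentage points) (larch / maple / neither)
2. excess of G over D in the product at the end, larch
3. excess of G over D in the product at the end, maple

- Q, charged at 0.530 M against 1.06 M of L and Z together, is the limiting reagent, and its balance says that each Q lost ends in G or in D, so D is the Q lost minus the G found.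
- From above the bracket is plain: D cannot fall below zero, so the excess stands at 100 % or under.
- From below, my own reckoning lets D hide up to two scatters behind the last south reading of G, 10.7 %, which allows an excess of 68.5 %.
- Taking the 4 south readings together tightens this to a leak ceiling, two scatters over the root of the summed squares of G, of 0.134, and so to a floor of 76.3 %; this holds over the south span of G, and no earlier run changes the charge of E.
- Read as an inverse selectivity factor, this ceiling asks for a factor of 7.46, whereas the forecast says “Z therefore reacts at least about 15 times slower than L”.
- The forecast gives 95 % for larch and 97 % for maple, answers neither, and stands inside the bracket.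
- The flask gives 97.5 % for larch and 98.0 % for maple, so the answer is neither.

    Q + E + Z → E + D (k = 0.0120 L² mol⁻² s⁻¹)
    E ⇌ J (K = 21.0, k = 4.40 × 10⁻⁴ s⁻¹)
    Q + E + L → E + G (k = 1.40 L² mol⁻² s⁻¹)
    E → X (k = 0.00130 s⁻¹)

- Maple stays within 5 points of its excess with E anywhere from 0.66 mM to 42 mM, at least, the search going no further.
- Larch at 8.00 min holds D 0.350 % against G 28.0 %, a leak ratio of 0.0125, less than the ceiling of 0.134, and maple left until 3.0 min holds a leak ratio of 0.0107, which makes its excess 97.9 %.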